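Which flask ends highest in ring, and does heat help it get there?

* the flask that comes out highest in amount of ring, in percent of the substrate charged, or "all alike" when all lie within 1.5 percentage points (eta / alpha / gamma / beta / all alike)
* ring at the end, in percent of the substrate charged, eta
* ring at the end, in percent of the substrate charged, alpha
* ring at the end, in percent of the substrate charged, gamma
* ring at the end, in percent of the substrate charged, beta

| setting | north-west | eta | alpha | gamma | beta |
|---|---|---|---|---|---|
| substrate | 1.8 M | 0.92 M | 0.92 M | 0.92 M | 0.92 M |
| gas | 86 mM (held) | 86 mM (held) | 86 mM (held) | 86 mM (held) | 86 mM (held) |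
| temperature | 90 °C | 90 °C | 115 °C | 65 °C |  |
| remark | run made earlier |  |  |  | at 65 °C until 80 min, from then on at 115 °C |
| time |  | 2.0 h | 2.0 h | 2.0 h | 2.0 h |

north-west run (percent of the substrate charged)

| time / min | ring / % | substrate / % |
|---|---|---|
| 3.00 | 1.1 | 87.3 |
| 5.00 | 0.7 | 79.4 |
| 8.00 | 0.9 | 68.3 |
| 12.0 | 2.6 | 54.0 |
| 20.0 | 4.5 | 31.6 |
| 40.0 | 17.0 | 7.3 |

(each reading ± 1 percentage point)

- at the start none of the gas is in solution
- the earlier runs do not show what temperature does; that part of a forecast is a guess

Two chemists read the north-west run. At 40.0 min its substrate stands at 7.3% and its ring at 17.0%, so 75.7% of the charge sits in something unseen. The first chemist takes substrate as falling by a constant fraction, with one slow step behind it. Percentages then ignore the charge, and hotter is better. The second sees that fraction per minute drift upward in the readings, from 0.0453 min⁻¹ over the first 3.00 min to 0.0654 min⁻¹ over 40.0 min, so she reads a roughly steady molar rate instead, 0.0590 M min⁻¹ between 3.00 min and 20.0 min.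

With 0.92 M charged, this gives 15.6 min: the clearing time, the charge divided by that molar rate. It is a yardstick taken at 90 °C, and it scales with the charge. She argues that substrate and the unseen form stand together for about this span, so any reaction between them costs a share that grows with the charge. Beta's cold stage lasts 5.13 of these clearing times reckoned at 90 °C. The earlier runs do not show what temperature does, so her bet that beta ends above alpha is a guess.

The forecast takes the first side: alpha highest, with eta 55%, alpha 90%, gamma 6% and beta 78%. Its ground is “Alpha then nears completion”.

The simulation gives beta highest at 87.2%, with alpha 77.9%, eta 65.5% and gamma 11.1%. The first view keeps the flasks held at one temperature at the asked time, where alpha stands above eta and gamma. Left until 20.0 h, though, eta holds 82.3% of ring, more than alpha's 77.9%.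

    activated form → ring (k = 2.90 × 10⁻⁴ s⁻¹, Ea = 99.0 kJ mol⁻¹)
    gas ⇌ activator, rate k2*(csat - [activator]) (kL = 0.00950 s⁻¹)
    2 substrate → homo dimer (k = 1.20 × 10⁻⁶ M⁻¹ s⁻¹, Ea = 110 kJ mol⁻¹)
    substrate + activator → activated form (k = 0.0340 M⁻¹ s⁻¹, Ea = 56.0 kJ mol⁻¹)
    substrate + activated form → open dimer (k = 5.10 × 10⁻⁴ M⁻¹ s⁻¹, Ea = 69.0 kJ mol⁻¹)
    substrate ⇌ dormant form (K = 0.660, k = 3.10 × 10⁻⁴ s⁻¹, Ea = 123 kJ mol⁻¹, ΔH = 0 kJ mol⁻¹)
    (constants at 90 °C)

In beta, up to the change at 80 min, substrate, the limiting reagent, fell to 4.80% while activated form built up to 75.3% and open dimer reached 10.9%. After the change, at 115 °C, activated form fell to 0.288% by 2.00 h, leaving beta with 87.2% ring and 12.5% open dimer, each open dimer counted as two. The neighbour, the same flask as beta with 0.23 M of substrate, has a clearing time of 3.90 min, a quarter of beta's 15.6 min, so an open-dimer share taken as proportional to the clearing time is estimated at 3.12%. The computed neighbour flask holds 2.97% open dimer and 96.7% ring.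

All runs were computed for an exercise; scatter was added.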